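The constants used here were set for the occasion; the rest is arithmetic.

The two routes in these flasks differ by 66.0 kJ mol⁻¹ in apparent barrier, the right-handed route being the higher, and I carried the selectivity from one temperature to another by that number.

    partner + catalyst intermediate A → free catalyst + left-handed product (k1 = 130 M⁻¹ s⁻¹, Ea1 = 49.0 kJ mol⁻¹)
    free catalyst + right-handed substrate ⇌ catalyst intermediate B (K2 = 100 M⁻¹, k2 = 23000 M⁻¹ s⁻¹, Ea2 = 18.0 kJ mol⁻¹, ΔH2 = −22.0 kJ mol⁻¹)
    free catalyst + left-handed substrate ⇌ catalyst intermediate A (K3 = 17 M⁻¹, k3 = 13000 M⁻¹ s⁻¹, Ea3 = 37.0 kJ mol⁻¹, ΔH3 = −75.0 kJ mol⁻¹)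
    partner + catalyst intermediate B → free catalyst + right-handed product (k4 = 44 M⁻¹ s⁻¹, Ea4 = 62.0 kJ mol⁻¹)
    partner → decomposed reagent (k5 = 0.0068 s⁻¹, Ea5 = 97.0 kJ mol⁻¹)
    partner + precatalyst → free catalyst + spent reagent (k6 = 0.052 M⁻¹ s⁻¹, Ea6 = 75.0 kJ mol⁻¹)
    (constants at 100 °C)

| setting | cedar | ash | larch |
|---|---|---|---|
| left-handed substrate | 20 mM | 20 mM | 20 mM |
| partner | 30.0 mM | 30.0 mM | 30.0 mM |
| precatalyst | 22 µM | 22 µM | 22 µM |
| right-handed substrate | 20 mM | 20 mM | 20 mM |
| temperature | 100 °C | 125 °C | 75 °C |
| time | 2.5 min | 2.5 min | 2.5 min |

- free catalyst is single-handed; left-handed substrate and right-handed substrate are mirror images of each other, charged as a racemate, each of them at the stated concentration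
- constants are those at 100 °C; use the activation energies and enthalpies for any other temperature

- the flask with the highest share of left-handed product in all that became left-handed product or right-handed product ("all alike" if they lie within 1.5 percentage points) (cedar / ash / larch / all alike)
- share of left-handed product in all that became left-handed product or right-handed product, cedar
- share of left-handed product in all that became left-handed product or right-handed product, ash
- share of left-handed product in all that became left-handed product or right-handed product, larch

1. Precatalyst reacts with partner to release free catalyst. Free catalyst reversibly binds left-handed substrate as catalyst intermediate A, with equilibrium constant K_A, and right-handed substrate as catalyst intermediate B, with K_B. Partner then turns intermediate A into left-handed product, with rate constant k_A, and intermediate B into right-handed product, with k_B. Partner also decomposes by itself.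

2. The puzzle is in larch. At 75 °C, K_B is 166 M⁻¹ and K_A is 96.5 M⁻¹, so larch should hold more intermediate B than intermediate A. Yet I expected more left-handed product there.

3. In larch, k_A is 41.8 M⁻¹ s⁻¹, so partner at its charge of 30.0 mM consumes intermediate A at 1.25 s⁻¹ at the start, whereas intermediate A unbinds far faster, at 57.2 s⁻¹. I therefore treated binding as a pre-equilibrium, and assumed the same for cedar and ash.

4. The two product rates are then k_A K_A [partner][free catalyst][left-handed substrate] and k_B K_B [partner][free catalyst][right-handed substrate]. Partner and free catalyst cancel in their ratio, however they change with time. I assumed that the two substrates stay nearly equal, so integrating over the run gives a constant product ratio.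

5. I call this the selectivity factor ρ = k_A K_A/(k_B K_B). It is 0.502 at 100 °C, and the barrier difference scales it with temperature. In larch, ρ is 2.31.

6. That clears the puzzle. In larch, k_B is 10.5 M⁻¹ s⁻¹, so k_A/k_B is 3.98, which outweighs K_B/K_A, 1.72. In larch, intermediate A is bound less strongly but reacts with partner faster.

7. The left-handed share is ρ/(1+ρ). I committed to 33.4% for cedar, 11.7% for ash and 69.8% for larch, so larch has the highest share.

The forecast named larch, gave 33.5% for cedar, 11.8% for ash and 69.4% for larch, 0.40 percentage points below my larch figure, and held that “the share is set almost entirely by the ratio” of the two routes.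

The simulation gave larch, with 33.5% for cedar, 11.7% for ash and 69.5% for larch.

After 2.50 min, larch held 1.17% of its catalyst as intermediate A and 2.05% as intermediate B, yet it had made 0.0576% left-handed product and 0.0253% right-handed product, reckoned on the two substrates charged together. That reads as a ratio of 2.28 against my ρ of 2.31. Carrying ρ to a flask like larch kept at 100 °C gives 0.502, hence a share of 33.4%. That neighbouring flask gave 33.5%, with 99.7% of its left-handed substrate and 99.4% of its right-handed substrate still unbound.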